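## Retrosynthetic overview

1. The target is (−)-epigallocatechin 3-O-gallate-(4β→8)-(−)-epigallocatechin (upper unit: rings A/C/B plus galloyl ester; lower unit: rings D/F/E). The last C–C disconnection is C4(upper)–C8(ring D), made by Friedel–Crafts coupling of a C4 cation from a benzylated, galloylated (−)-epigallocatechin (chiral pool: C2 and C3 bought, C4 relayed, gallate attached by esterification) with a benzylated epigallocatechin.
2. The lower unit is built de novo: pyran ring F is opened at O1–C2 (Mitsunobu closure with inversion) to an anti-1,2-diol derivative, whose C2 carbinol comes from chelation-controlled reduction of an aryl ketone, itself unmasked from a 1-arylvinyl group.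
3. Key disconnection: C4–C4a and C2–C3 of ring F in one enantioselective Pd-catalysed conjunctive cross-coupling of a ring-D aryl triflate, a vinyl group (C3–C4) and a 1-arylvinyl group (C2 with ring E) assembled on boron; C3 is set by the catalyst and C2 is relayed from it.
4. Enabling feature: C3 of ring F is a secondary carbinol lying between C4 (a CH2 on C4a of the phloroglucinol-type ring D) and the benzylic C2 that carries ring E. It is therefore the oxidation product of a secondary boronate flanked by an aryl–CH2 and a carbon that can migrate from boron.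
5. Ring order: rings D and E enter as preformed arenes, ring F is the only ring constructed (step 12), rings A, B and C come intact from (−)-epigallocatechin and the galloyl ring from 3,4,5-tris(benzyloxy)benzoic acid.

Key step: step 7

Remark on the chemistry: L* denotes (Sp,Sp)-MandyPhos, 1,1′-bis[bis(4-methoxy-3,5-dimethylphenyl)phosphino]-2,2′-bis[(R)-α-(dimethylamino)benzyl]ferrocene. Its sense of induction is assumed to match that of simpler aryl triflate/vinylboron couplings and to give the (R)-boronate 13; if a test run shows the opposite sense, the mirror-image ligand is used.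

## Route

Step 1
Reactants: 1 2,4,6-trihydroxybenzaldehyde
Product: 2 2,4-bis(benzyloxy)-6-hydroxybenzaldehyde
Conditions: BnBr (2.1 equiv), K2CO3, DMF, rt
Reagents that add atoms: benzyl bromide, BrCc1ccccc1
Why: Williamson etherification; the hydroxyl para to the formyl group and one ortho hydroxyl are alkylated, while the remaining ortho hydroxyl, held in a hydrogen bond to the aldehyde, should stay free.

Step 2
Reactants: 2 2,4-bis(benzyloxy)-6-hydroxybenzaldehyde
Product: 3 2,4-bis(benzyloxy)-6-(methoxymethoxy)benzaldehyde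
Conditions: MOMCl, i-Pr2NEt, CH2Cl2, 0 °C → 40 °C
Reagents that add atoms: chloromethyl methyl ether, COCCl
Why: O-alkylation (acetal formation) of the chelated phenol gives the future O1 a protecting group that is orthogonal to benzyl.

Step 3
Reactants: 3 2,4-bis(benzyloxy)-6-(methoxymethoxy)benzaldehyde
Product: 5 2,4-bis(benzyloxy)-6-(methoxymethoxy)phenol, via aryl formate 4 (not isolated)
Conditions: mCPBA, NaHCO3, CH2Cl2, 0 °C → rt; then K2CO3 (cat.), MeOH, rt
Reagents that add atoms: 3-chloroperoxybenzoic acid, OOC(=O)c1cccc(Cl)c1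
Why: Dakin-type Baeyer–Villiger oxidation; the electron-rich trioxygenated aryl group migrates to oxygen and methanolysis of the formate leaves the phenol needed for the triflate.

Step 4
Reactants: 5 2,4-bis(benzyloxy)-6-(methoxymethoxy)phenol
Product: 6 2,4-bis(benzyloxy)-6-(methoxymethoxy)phenyl trifluoromethanesulfonate
Conditions: KN(SiMe3)2, PhNTf2, THF, −78 °C → 0 °C
Reagents that add atoms: N-phenylbis(trifluoromethanesulfonimide), O=S(=O)(N(c1ccccc1)S(=O)(=O)C(F)(F)F)C(F)(F)F
Why: O-sulfonylation of the hindered, oxidation-sensitive phenoxide with a mild triflyl donor that leaves the MOM ether untouched.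

Step 5
Reactants: 7 3,4,5-tris(benzyloxy)benzaldehyde
Product: 8 1,2,3-tris(benzyloxy)-5-ethynylbenzene
Conditions: dimethyl (1-diazo-2-oxopropyl)phosphonate, K2CO3, MeOH/THF, rt
Reagents that add atoms: dimethyl (1-diazo-2-oxopropyl)phosphonate, COP(=O)(OC)C(=[N+]=[N-])C(C)=O
Why: Ohira–Bestmann (Seyferth–Gilbert) homologation converts the aldehyde into the terminal alkyne under mild base.

Step 6
Reactants: 8 1,2,3-tris(benzyloxy)-5-ethynylbenzene
Product: 9 4,4,5,5-tetramethyl-2-{1-[3,4,5-tris(benzyloxy)phenyl]ethenyl}-1,3,2-dioxaborolane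
Conditions: B2pin2, CuCl (5 mol %), 1,3-bis(2,4,6-trimethylphenyl)imidazolinium chloride (5 mol %), NaOt-Bu (10 mol %), MeOH (2 equiv), THF, −50 °C → −15 °C
Reagents that add atoms: bis(pinacolato)diboron, CC1(C)OB(OC1(C)C)B1OC(C)(C)C(C)(C)O1
Why: copper-catalysed Markovnikov protoboration of a terminal aryl alkyne; the N-aryl carbene–copper boryl places boron on the internal carbon and methanol protonates the alkenylcopper.

Step 7
Reactants: 9 4,4,5,5-tetramethyl-2-{1-[3,4,5-tris(benzyloxy)phenyl]ethenyl}-1,3,2-dioxaborolane; 10 tetravinylstannane; 6 2,4-bis(benzyloxy)-6-(methoxymethoxy)phenyl trifluoromethanesulfonate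
Product: 14 (2R)-1-[2,4-bis(benzyloxy)-6-(methoxymethoxy)phenyl]-3-[3,4,5-tris(benzyloxy)phenyl]but-3-en-2-ol, via vinyllithium 11 (not isolated), via lithium bis(alkenyl)borate 12 (not isolated), via allylic pinacol boronate 13 (not isolated)
Conditions: 10 (0.27 equiv), n-BuLi, Et2O, 0 °C; 9, THF, −78 °C → rt; then 6, Pd(OAc)2 (3 mol %), L* (3.6 mol %), THF, 60 °C; then NaOH (3 M aq), H2O2 (30 %), 0 °C → rt
Reagents that add atoms: hydrogen peroxide, OO
Why: Enantioselective palladium-catalysed conjunctive cross-coupling, whose closest known form is the coupling of bis(alkenyl)borates with aryl triflates under Pd(OAc)2 and this ferrocenyl diphosphine to give α-chiral allyl boronates. Zerovalent palladium inserts into the C–OTf bond of 6, the cationic divalent arylpalladium binds the unsubstituted vinyl group of 12 and thereby triggers an anti 1,2-metallate shift in which the 1-arylvinyl group moves from boron to the boron-bearing carbon (C2–C3 bond) while palladium takes the terminal carbon, and reductive elimination joins this carbon to the aryl ring (C4–C4a bond). No ring is closed here: the step assembles the open C6–C3–C6 chain of the lower unit, and ring F is closed later in step 12. The single new stereocentre, C3, is set by the catalyst, whose chiral diphosphine selects the face of the vinyl group that palladium binds; oxidation of the C–B bond with retention then gives the (R)-carbinol. The step needs chemoselectivity between the two alkenyl groups on boron and between conjunctive coupling and direct Suzuki-type transmetalation: the 1,1-disubstituted arylvinyl group is too hindered to be the π-acceptor, so it migrates and the vinyl group accepts, and the non-coordinating triflate (no halide is present, the vinyllithium being made halide-free) keeps palladium cationic so that alkene binding outruns transmetalation. The regiochemistry (aryl on the terminal CH2, migrating carbon on the carbon that keeps boron) is inherent in the metallate shift.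

Step 8
Reactants: 14 (2R)-1-[2,4-bis(benzyloxy)-6-(methoxymethoxy)phenyl]-3-[3,4,5-tris(benzyloxy)phenyl]but-3-en-2-ol
Product: 15 1,5-bis(benzyloxy)-2-{(2R)-2-(benzyloxy)-3-[3,4,5-tris(benzyloxy)phenyl]but-3-en-1-yl}-3-(methoxymethoxy)benzene
Conditions: NaH, BnBr, n-Bu4NI (cat.), THF/DMF, 0 °C → rt
Reagents that add atoms: benzyl bromide, BrCc1ccccc1
Why: Williamson etherification of the allylic alcohol; the benzyl ether shields C3–O from glycol cleavage in step 9 and serves as the chelating group in step 10, without touching the stereocentre.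

Step 9
Reactants: 15 1,5-bis(benzyloxy)-2-{(2R)-2-(benzyloxy)-3-[3,4,5-tris(benzyloxy)phenyl]but-3-en-1-yl}-3-(methoxymethoxy)benzene
Product: 17 (2R)-2-(benzyloxy)-3-[2,4-bis(benzyloxy)-6-(methoxymethoxy)phenyl]-1-[3,4,5-tris(benzyloxy)phenyl]propan-1-one, via vicinal diol 16 (not isolated)
Conditions: OsO4 (2 mol %), NaIO4, 2,6-lutidine, dioxane/H2O, rt
Reagents that add atoms: sodium periodate, [Na+].[O-]I(=O)(=O)=O; osmium tetroxide (catalytic oxygen carrier), O=[Os](=O)(=O)=O
Why: Lemieux–Johnson oxidation (dihydroxylation, then periodate glycol cleavage) removes the auxiliary methylene carbon and unveils the C2 aryl ketone; the lutidine buffer should keep the α-alkoxy stereocentre from enolising.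

Step 10
Reactants: 17 (2R)-2-(benzyloxy)-3-[2,4-bis(benzyloxy)-6-(methoxymethoxy)phenyl]-1-[3,4,5-tris(benzyloxy)phenyl]propan-1-one
Product: 18 (1S,2R)-2-(benzyloxy)-3-[2,4-bis(benzyloxy)-6-(methoxymethoxy)phenyl]-1-[3,4,5-tris(benzyloxy)phenyl]propan-1-ol
Conditions: Zn(BH4)2, Et2O, −30 °C → 0 °C
Reagents that add atoms: none
Why: chelation-controlled (Cram-chelate) reduction; zinc bridges the ketone and benzyloxy oxygens and hydride arrives from the face of C3–H, so the new C2 carbinol should be anti to C3–O (1S).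

Step 11
Reactants: 18 (1S,2R)-2-(benzyloxy)-3-[2,4-bis(benzyloxy)-6-(methoxymethoxy)phenyl]-1-[3,4,5-tris(benzyloxy)phenyl]propan-1-ol
Product: 19 3,5-bis(benzyloxy)-2-{(2R,3S)-2-(benzyloxy)-3-hydroxy-3-[3,4,5-tris(benzyloxy)phenyl]propyl}phenol
Conditions: HCl (0.5 M), MeOH/THF, rt → 40 °C
Reagents that add atoms: none
Why: acid-catalysed acetal exchange removes the phenolic MOM group; the benzylic alcohol, poorly ionisable next to a pyrogallol-type ring and a β-alkoxy group, should survive these mild conditions.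

Step 12
Reactants: 19 3,5-bis(benzyloxy)-2-{(2R,3S)-2-(benzyloxy)-3-hydroxy-3-[3,4,5-tris(benzyloxy)phenyl]propyl}phenol
Product: 20 (2R,3R)-3,5,7-tris(benzyloxy)-2-[3,4,5-tris(benzyloxy)phenyl]-3,4-dihydro-2H-chromene (hexa-O-benzyl-(−)-epigallocatechin)
Conditions: PPh3, DIAD, THF, 0 °C → rt
Reagents that add atoms: none
Why: intramolecular Mitsunobu etherification; the phenol displaces the activated benzylic alcohol in a 6-exo-tet SN2 closure of ring F with inversion at C2, turning the anti relationship into the 2,3-cis (2R,3R) flavan.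

Step 13
Reactants: 21 (−)-epigallocatechin
Product: 22 (2R,3R)-5,7-bis(benzyloxy)-2-[3,4,5-tris(benzyloxy)phenyl]-3,4-dihydro-2H-chromen-3-ol (penta-O-benzyl-(−)-epigallocatechin)
Conditions: BnBr (5.5 equiv), K2CO3, DMF (degassed), 0 °C → rt, Ar
Reagents that add atoms: benzyl bromide, BrCc1ccccc1
Why: Williamson etherification of the five phenols; the carbonate base deprotonates only the phenols, so the secondary C3 hydroxyl stays free, and low temperature with exclusion of oxygen should limit C2 epimerisation and autoxidation.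

Step 14
Reactants: 22 penta-O-benzyl-(−)-epigallocatechin
Product: 23 (2R,3R,4S)-5,7-bis(benzyloxy)-4-(2-ethoxyethoxy)-2-[3,4,5-tris(benzyloxy)phenyl]-3,4-dihydro-2H-chromen-3-ol (4β-ether, 3,4-trans)
Conditions: DDQ (2 equiv), 2-ethoxyethanol, CH2Cl2, rt
Reagents that add atoms: 2-ethoxyethanol, OCCOCC
Why: benzylic oxidation by hydride abstraction at C4, the position activated by the ortho and para oxygens of ring A; the cation is trapped by the alcohol anti to the C3 hydroxyl, storing C4 as a latent cation.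

Step 15
Reactants: 23 4β-(2-ethoxyethoxy)-penta-O-benzyl-(−)-epigallocatechin; 24 3,4,5-tris(benzyloxy)benzoic acid
Product: 25 (2R,3R,4S)-5,7-bis(benzyloxy)-4-(2-ethoxyethoxy)-2-[3,4,5-tris(benzyloxy)phenyl]-3,4-dihydro-2H-chromen-3-yl 3,4,5-tris(benzyloxy)benzoate
Conditions: 24 (1.5 equiv), DCC, DMAP, CH2Cl2, 0 °C → rt
Reagents that add atoms: none
Why: Steglich esterification; the acylpyridinium formed from the O-acylisourea acylates the hindered C3 hydroxyl under non-acidic conditions that leave the acid-labile 4-ether and all three stereocentres untouched.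

Step 16
Reactants: 25 4β-(2-ethoxyethoxy)-octa-O-benzyl-(−)-epigallocatechin 3-O-gallate; 20 hexa-O-benzyl-(−)-epigallocatechin
Product: 26 (2R,3R,4R)-5,7-bis(benzyloxy)-4-{(2R,3R)-3,5,7-tris(benzyloxy)-2-[3,4,5-tris(benzyloxy)phenyl]-3,4-dihydro-2H-chromen-8-yl}-2-[3,4,5-tris(benzyloxy)phenyl]-3,4-dihydro-2H-chromen-3-yl 3,4,5-tris(benzyloxy)benzoate
Conditions: TMSOTf (0.2 equiv), CH2Cl2, −78 °C → −40 °C; 20 in excess (2 equiv), surplus recovered
Reagents that add atoms: none
Why: Lewis-acid-promoted Friedel–Crafts interflavan coupling; ionisation of the 4-ether gives a C4 cation bridged by the neighbouring galloyl carbonyl, and C8 of 20, the most nucleophilic position of a 5,7-dibenzyloxyflavan, attacks anti to the C3 substituent, setting upper C4 as 4β (3,4-trans, 4R).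

Step 17
Reactants: 26 tetradeca-O-benzyl dimer
Product: 27 (−)-epigallocatechin 3-O-gallate-(4β→8)-(−)-epigallocatechin (target)
Conditions: H2 (1 atm), Pd(OH)2/C, THF/MeOH/H2O, rt
Reagents that add atoms: none
Why: hydrogenolysis cleaves the thirteen aryl benzyl ethers and the C3 alkyl benzyl ether under neutral conditions that should leave the gallate ester, the interflavan bond and all five stereocentres untouched.

## Compound list

1 | 2,4,6-trihydroxybenzaldehyde | O=Cc1c(O)cc(O)cc1O | starting material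
2 | 2,4-bis(benzyloxy)-6-hydroxybenzaldehyde | O=Cc1c(O)cc(OCc2ccccc2)cc1OCc1ccccc1 | intermediate
3 | 2,4-bis(benzyloxy)-6-(methoxymethoxy)benzaldehyde | O=Cc1c(OCOC)cc(OCc2ccccc2)cc1OCc1ccccc1 | intermediate
4 | 2,4-bis(benzyloxy)-6-(methoxymethoxy)phenyl formate (not isolated) | O=COc1c(OCOC)cc(OCc2ccccc2)cc1OCc1ccccc1 | intermediate
5 | 2,4-bis(benzyloxy)-6-(methoxymethoxy)phenol | Oc1c(OCOC)cc(OCc2ccccc2)cc1OCc1ccccc1 | intermediate
6 | 2,4-bis(benzyloxy)-6-(methoxymethoxy)phenyl trifluoromethanesulfonate | FC(F)(F)S(=O)(=O)Oc1c(OCOC)cc(OCc2ccccc2)cc1OCc1ccccc1 | intermediate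
7 | 3,4,5-tris(benzyloxy)benzaldehyde | O=Cc1cc(OCc2ccccc2)c(OCc2ccccc2)c(OCc2ccccc2)c1 | starting material
8 | 1,2,3-tris(benzyloxy)-5-ethynylbenzene | C#Cc1cc(OCc2ccccc2)c(OCc2ccccc2)c(OCc2ccccc2)c1 | intermediate
9 | 4,4,5,5-tetramethyl-2-{1-[3,4,5-tris(benzyloxy)phenyl]ethenyl}-1,3,2-dioxaborolane | C=C(B1OC(C)(C)C(C)(C)O1)c1cc(OCc2ccccc2)c(OCc2ccccc2)c(OCc2ccccc2)c1 | intermediate
10 | tetravinylstannane | C=C[Sn](C=C)(C=C)C=C | starting material
11 | vinyllithium (not isolated) | [Li]C=C | intermediate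
12 | lithium (ethenyl){1-[3,4,5-tris(benzyloxy)phenyl]ethenyl}(pinacolato)borate (not isolated) | [Li+].C=C[B-]1(OC(C)(C)C(C)(C)O1)C(=C)c1cc(OCc2ccccc2)c(OCc2ccccc2)c(OCc2ccccc2)c1 | intermediate
13 | 2-{(2R)-1-[2,4-bis(benzyloxy)-6-(methoxymethoxy)phenyl]-3-[3,4,5-tris(benzyloxy)phenyl]but-3-en-2-yl}-4,4,5,5-tetramethyl-1,3,2-dioxaborolane (not isolated) | C=C(c1cc(OCc2ccccc2)c(OCc2ccccc2)c(OCc2ccccc2)c1)[C@H](B1OC(C)(C)C(C)(C)O1)Cc1c(OCOC)cc(OCc2ccccc2)cc1OCc1ccccc1 | intermediate
14 | (2R)-1-[2,4-bis(benzyloxy)-6-(methoxymethoxy)phenyl]-3-[3,4,5-tris(benzyloxy)phenyl]but-3-en-2-ol | C=C(c1cc(OCc2ccccc2)c(OCc2ccccc2)c(OCc2ccccc2)c1)[C@H](O)Cc1c(OCOC)cc(OCc2ccccc2)cc1OCc1ccccc1 | intermediate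
15 | 1,5-bis(benzyloxy)-2-{(2R)-2-(benzyloxy)-3-[3,4,5-tris(benzyloxy)phenyl]but-3-en-1-yl}-3-(methoxymethoxy)benzene | C=C(c1cc(OCc2ccccc2)c(OCc2ccccc2)c(OCc2ccccc2)c1)[C@H](OCc1ccccc1)Cc1c(OCOC)cc(OCc2ccccc2)cc1OCc1ccccc1 | intermediate
16 | (3R)-3-(benzyloxy)-4-[2,4-bis(benzyloxy)-6-(methoxymethoxy)phenyl]-2-[3,4,5-tris(benzyloxy)phenyl]butane-1,2-diol, both C2 epimers (not isolated) | OCC(O)(c1cc(OCc2ccccc2)c(OCc2ccccc2)c(OCc2ccccc2)c1)[C@H](OCc1ccccc1)Cc1c(OCOC)cc(OCc2ccccc2)cc1OCc1ccccc1 | intermediate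
17 | (2R)-2-(benzyloxy)-3-[2,4-bis(benzyloxy)-6-(methoxymethoxy)phenyl]-1-[3,4,5-tris(benzyloxy)phenyl]propan-1-one | O=C(c1cc(OCc2ccccc2)c(OCc2ccccc2)c(OCc2ccccc2)c1)[C@H](OCc1ccccc1)Cc1c(OCOC)cc(OCc2ccccc2)cc1OCc1ccccc1 | intermediate
18 | (1S,2R)-2-(benzyloxy)-3-[2,4-bis(benzyloxy)-6-(methoxymethoxy)phenyl]-1-[3,4,5-tris(benzyloxy)phenyl]propan-1-ol | O[C@@H](c1cc(OCc2ccccc2)c(OCc2ccccc2)c(OCc2ccccc2)c1)[C@H](OCc1ccccc1)Cc1c(OCOC)cc(OCc2ccccc2)cc1OCc1ccccc1 | intermediate
19 | 3,5-bis(benzyloxy)-2-{(2R,3S)-2-(benzyloxy)-3-hydroxy-3-[3,4,5-tris(benzyloxy)phenyl]propyl}phenol | O[C@@H](c1cc(OCc2ccccc2)c(OCc2ccccc2)c(OCc2ccccc2)c1)[C@H](OCc1ccccc1)Cc1c(O)cc(OCc2ccccc2)cc1OCc1ccccc1 | intermediate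
20 | (2R,3R)-3,5,7-tris(benzyloxy)-2-[3,4,5-tris(benzyloxy)phenyl]-3,4-dihydro-2H-chromene | O(Cc1ccccc1)[C@@H]1Cc2c(OCc3ccccc3)cc(OCc3ccccc3)cc2O[C@@H]1c1cc(OCc2ccccc2)c(OCc2ccccc2)c(OCc2ccccc2)c1 | intermediate
21 | (−)-epigallocatechin, (2R,3R) | O[C@@H]1Cc2c(O)cc(O)cc2O[C@@H]1c1cc(O)c(O)c(O)c1 | starting material
22 | (2R,3R)-5,7-bis(benzyloxy)-2-[3,4,5-tris(benzyloxy)phenyl]-3,4-dihydro-2H-chromen-3-ol (penta-O-benzyl-(−)-epigallocatechin) | O[C@@H]1Cc2c(OCc3ccccc3)cc(OCc3ccccc3)cc2O[C@@H]1c1cc(OCc2ccccc2)c(OCc2ccccc2)c(OCc2ccccc2)c1 | intermediate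
23 | (2R,3R,4S)-5,7-bis(benzyloxy)-4-(2-ethoxyethoxy)-2-[3,4,5-tris(benzyloxy)phenyl]-3,4-dihydro-2H-chromen-3-ol | O[C@@H]1[C@@H](OCCOCC)c2c(OCc3ccccc3)cc(OCc3ccccc3)cc2O[C@@H]1c1cc(OCc2ccccc2)c(OCc2ccccc2)c(OCc2ccccc2)c1 | intermediate
24 | 3,4,5-tris(benzyloxy)benzoic acid | OC(=O)c1cc(OCc2ccccc2)c(OCc2ccccc2)c(OCc2ccccc2)c1 | starting material
25 | (2R,3R,4S)-5,7-bis(benzyloxy)-4-(2-ethoxyethoxy)-2-[3,4,5-tris(benzyloxy)phenyl]-3,4-dihydro-2H-chromen-3-yl 3,4,5-tris(benzyloxy)benzoate | O=C(O[C@@H]1[C@@H](OCCOCC)c2c(OCc3ccccc3)cc(OCc3ccccc3)cc2O[C@@H]1c1cc(OCc2ccccc2)c(OCc2ccccc2)c(OCc2ccccc2)c1)c1cc(OCc2ccccc2)c(OCc2ccccc2)c(OCc2ccccc2)c1 | intermediate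
26 | tetradeca-O-benzyl dimer, upper unit (2R,3R,4R), lower unit (2R,3R) | O=C(O[C@@H]1[C@@H](c2c(OCc4ccccc4)cc(OCc4ccccc4)c3c2O[C@H](c2cc(OCc4ccccc4)c(OCc4ccccc4)c(OCc4ccccc4)c2)[C@H](OCc2ccccc2)C3)c2c(OCc3ccccc3)cc(OCc3ccccc3)cc2O[C@@H]1c1cc(OCc2ccccc2)c(OCc2ccccc2)c(OCc2ccccc2)c1)c1cc(OCc2ccccc2)c(OCc2ccccc2)c(OCc2ccccc2)c1 | intermediate
27 | (−)-epigallocatechin 3-O-gallate-(4β→8)-(−)-epigallocatechin, upper unit (2R,3R,4R), lower unit (2R,3R) | O=C(O[C@@H]1[C@@H](c2c(O)cc(O)c3c2O[C@H](c2cc(O)c(O)c(O)c2)[C@H](O)C3)c2c(O)cc(O)cc2O[C@@H]1c1cc(O)c(O)c(O)c1)c1cc(O)c(O)c(O)c1 | target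

## Step count and risk

Total step count: 17.
Longest linear sequence: 12 steps (1, 2, 3, 4, 7, 8, 9, 10, 11, 12, 16, 17).

The three steps most likely to fail:

**Step 7 (conjunctive coupling).** Oxidative addition into the doubly ortho-oxygenated, electron-rich triflate may be slow, an alkenyl group may transfer directly from boron to palladium (plain Suzuki product), or the enantioselectivity may erode with this hindered electrophile. The fallback sets C3 by an auxiliary-controlled glycolate alkylation that needs no arylpalladium species. It sets out from aldehyde 3. Reduction with NaBH4 (MeOH/THF, 0 °C) gives [2,4-bis(benzyloxy)-6-(methoxymethoxy)phenyl]methanol F1. This is converted with PBr3/pyridine (Et2O, −20 °C) into the labile 1,5-bis(benzyloxy)-2-(bromomethyl)-3-(methoxymethoxy)benzene F2, which is used at once to alkylate the sodium enolate (NaN(SiMe3)2, THF, −78 °C) of (S)-4-benzyl-3-[(benzyloxy)acetyl]oxazolidin-2-one. The enolate is attacked on the face away from the auxiliary benzyl group, giving (4S)-4-benzyl-3-{(2R)-2-(benzyloxy)-3-[2,4-bis(benzyloxy)-6-(methoxymethoxy)phenyl]propanoyl}-1,3-oxazolidin-2-one F3. Transamination with AlMe3/MeONHMe·HCl gives (2R)-2-(benzyloxy)-3-[2,4-bis(benzyloxy)-6-(methoxymethoxy)phenyl]-N-methoxy-N-methylpropanamide F4. Addition of 3,4,5-tris(benzyloxy)phenylmagnesium bromide (THF, 0 °C) then gives ketone 17, where the route is rejoined.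

**Step 12 (Mitsunobu ring closure).** The activated benzylic alcohol may ionise before it is displaced, which would cost the inversion and give the 2,3-trans ether, or it may eliminate. The fallback closes ring F by reductive etherification instead of SN2 displacement. It sets out from ketone 17. The MOM group is removed (HCl 0.5 M, MeOH/THF) to give (2R)-2-(benzyloxy)-3-[2,4-bis(benzyloxy)-6-hydroxyphenyl]-1-[3,4,5-tris(benzyloxy)phenyl]propan-1-one F5, which is in equilibrium with its cyclic hemiketal. Treatment with Et3SiH and BF3·OEt2 (CH2Cl2, −78 °C → −20 °C) reduces the cyclic 2-aryl oxocarbenium ion. Allylic strain with the 2-aryl group should hold the 3-benzyloxy group pseudo-axial, so hydride is expected to add anti to it and give the 2,3-cis ether 20, where the route is rejoined. The cis outcome would be checked by the H2/H3 coupling constant.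

**Step 16 (interflavan coupling).** The electrophile may condense with itself through its own C8, the dimer may react further to oligomers, or some 4→6 isomer may form. The fallback caps the nucleophilic position of the electrophile with bromine, so that the two halves can be used near 1:1. It sets out from 22. NBS (CH2Cl2, −20 °C) brominates C8 of ring A to give (2R,3R)-5,7-bis(benzyloxy)-8-bromo-2-[3,4,5-tris(benzyloxy)phenyl]-3,4-dihydro-2H-chromen-3-ol F6. DDQ/2-ethoxyethanol as in step 14 gives the 8-bromo-4β-(2-ethoxyethoxy) alcohol F7. Esterification with acid 24 (DCC, DMAP) as in step 15 gives the 8-bromo-4β-(2-ethoxyethoxy) gallate F8. TMSOTf-promoted coupling with 20 as in step 16 gives the 8-bromo tetradeca-O-benzyl dimer F9. Hydrogenolysis (H2, Pd(OH)2/C, Et3N, THF/MeOH) removes the bromine together with the benzyl groups and returns to the route at the target 27.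

## Further compounds

F1 | step 7 | [2,4-bis(benzyloxy)-6-(methoxymethoxy)phenyl]methanol | OCc1c(OCOC)cc(OCc2ccccc2)cc1OCc1ccccc1
F2 | step 7 | 1,5-bis(benzyloxy)-2-(bromomethyl)-3-(methoxymethoxy)benzene | BrCc1c(OCOC)cc(OCc2ccccc2)cc1OCc1ccccc1
F3 | step 7 | (4S)-4-benzyl-3-{(2R)-2-(benzyloxy)-3-[2,4-bis(benzyloxy)-6-(methoxymethoxy)phenyl]propanoyl}-1,3-oxazolidin-2-one | O=C1OC[C@H](Cc2ccccc2)N1C(=O)[C@H](OCc1ccccc1)Cc1c(OCOC)cc(OCc2ccccc2)cc1OCc1ccccc1
F4 | step 7 | (2R)-2-(benzyloxy)-3-[2,4-bis(benzyloxy)-6-(methoxymethoxy)phenyl]-N-methoxy-N-methylpropanamide | CON(C)C(=O)[C@H](OCc1ccccc1)Cc1c(OCOC)cc(OCc2ccccc2)cc1OCc1ccccc1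
F5 | step 12 | (2R)-2-(benzyloxy)-3-[2,4-bis(benzyloxy)-6-hydroxyphenyl]-1-[3,4,5-tris(benzyloxy)phenyl]propan-1-one | O=C(c1cc(OCc2ccccc2)c(OCc2ccccc2)c(OCc2ccccc2)c1)[C@H](OCc1ccccc1)Cc1c(O)cc(OCc2ccccc2)cc1OCc1ccccc1
F6 | step 16 | (2R,3R)-5,7-bis(benzyloxy)-8-bromo-2-[3,4,5-tris(benzyloxy)phenyl]-3,4-dihydro-2H-chromen-3-ol | O[C@@H]1Cc2c(OCc3ccccc3)cc(OCc3ccccc3)c(Br)c2O[C@@H]1c1cc(OCc2ccccc2)c(OCc2ccccc2)c(OCc2ccccc2)c1
F7 | step 16 | (2R,3R,4S)-5,7-bis(benzyloxy)-8-bromo-4-(2-ethoxyethoxy)-2-[3,4,5-tris(benzyloxy)phenyl]-3,4-dihydro-2H-chromen-3-ol | O[C@@H]1[C@@H](OCCOCC)c2c(OCc3ccccc3)cc(OCc3ccccc3)c(Br)c2O[C@@H]1c1cc(OCc2ccccc2)c(OCc2ccccc2)c(OCc2ccccc2)c1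
F8 | step 16 | (2R,3R,4S)-5,7-bis(benzyloxy)-8-bromo-4-(2-ethoxyethoxy)-2-[3,4,5-tris(benzyloxy)phenyl]-3,4-dihydro-2H-chromen-3-yl 3,4,5-tris(benzyloxy)benzoate | O=C(O[C@@H]1[C@@H](OCCOCC)c2c(OCc3ccccc3)cc(OCc3ccccc3)c(Br)c2O[C@@H]1c1cc(OCc2ccccc2)c(OCc2ccccc2)c(OCc2ccccc2)c1)c1cc(OCc2ccccc2)c(OCc2ccccc2)c(OCc2ccccc2)c1
F9 | step 16 | 8-bromo tetradeca-O-benzyl dimer (bromine on C8 of the upper unit) | O=C(O[C@@H]1[C@@H](c2c(OCc4ccccc4)cc(OCc4ccccc4)c3c2O[C@H](c2cc(OCc4ccccc4)c(OCc4ccccc4)c(OCc4ccccc4)c2)[C@H](OCc2ccccc2)C3)c2c(OCc3ccccc3)cc(OCc3ccccc3)c(Br)c2O[C@@H]1c1cc(OCc2ccccc2)c(OCc2ccccc2)c(OCc2ccccc2)c1)c1cc(OCc2ccccc2)c(OCc2ccccc2)c(OCc2ccccc2)c1
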